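At early times links climbed in both runs. The last two grey readings, 36% and 35%, were level within the scatter of 2 percentage points, but the last two red readings, 18% and 20%, could not tell me whether the red run had stopped climbing.

| flask | first end groups | second end groups | third end groups | remark | time |
|---|---|---|---|---|---|
| grey | 0.72 M | 1 equiv | 0.25 equiv | the very flask that is asked about, followed so far |  |
| red | 0.36 M | 1 equiv | 0.25 equiv | run made earlier |  |
| flask | 0.72 M | 1.00 equiv | 0.250 equiv |  | 1.0 h |

| run | time / min | links / % | first end groups / % |
|---|---|---|---|
| grey | 12.0 | 20 | 78 |
| grey | 25.0 | 32 | 64 |
| grey | 40.0 | 36 | 59 |
| grey | 50.0 | 35 | 56 |
| red | 3.00 | 3 | 96 |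
| red | 8.00 | 13 | 91 |
| red | 20.0 | 18 | 82 |
| red | 40.0 | 20 | 74 |

(readings scatter by 2 percentage points)

- alpha: at 1.0 h take out 90% of the links then present, then wait 1.0 h
- gamma: at 1.0 h add second end groups, 50.0% of the amount charged, then wait 1.0 h
- epsilon: change nothing and wait 1.0 h more
- delta: at 1.0 h add first end groups, 50.0% of the amount charged, then wait 1.0 h

- what is taken out of links is counted as made
- the numbers in the tables scatter with a standard deviation of 2 percentage points
- additions bring no volume worth counting

1. links, in percent of the first end groups first charged, at 1.0 h
2. which option adds most links ("none" when 2 percentage points or less is all one gets) (alpha / gamma / epsilon / delta / none)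
3. links present, with what was taken out counted in, in percent of the first end groups first charged, after gamma
4. links present, with what was taken out counted in, in percent of the first end groups first charged, after delta

The bench rule reads a flat curve as an equilibrium, so I tried it: with equal charges, links over the square of the first end groups left should give one mass-action quotient. The grey flask gave 1.55 /M at 50.0 min and the red 1.01 /M at 40.0 min, a ratio of 1.53. The red run might still have been on its way, so this ratio proved nothing, but it gave the rule no support and I looked for another reading.

I supposed instead that second end groups, the limiting reagent, also decay by a first-order route beside their second-order coupling. If the flat end marks their end, the grey charge times the fraction of first end groups left, over the logarithm of its inverse, gives 0.695 M, the break-even concentration: the concentration of first end groups at which coupling and loss take second end groups equally. Above it their decay leans to second order, below it to first. The red run, still falling, gave 0.885 M.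

The last grey reading left 0.403 M of first end groups, so added second end groups should couple in the share 36.7%. With 79.5% of the first end groups used appearing as links, gamma should add 15 points. I chose gamma.

The forecast gave 35.5% now, alpha as best, 45% after gamma and 46% after delta, holding that “the flask is essentially at equilibrium”. We parted on the best option.

The grey flask gave 37.2%, with gamma best, 52.8% after gamma and 39.3% after delta.

    second end groups + third end groups → links of the second sort (k = 9.30 × 10⁻⁴ /M/s)
    first end groups + second end groups → links (k = 7.50 × 10⁻⁴ /M/s)
    second end groups → decomposed reagent (k = 3.90 × 10⁻⁴ /s)
    links → over-reaction product (k = 8.20 × 10⁻⁸ /s)
    links ⇌ isomer of the product (K = 0.150, k = 5.10 × 10⁻⁴ /s)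

Gamma added 16 points against my reckoned 15 points, and at 1.0 h the grey flask kept 4.6% of its second end groups. For the neighbour charged with 2.50 equiv of second end groups I used the same balance with the break-even concentration 0.695 M: bringing first end groups down to the 18.7% it held needs 2.43 equiv, coupling and loss together. That neighbour had spent 2.24, and its links stood at 70.8%.

The readings stem from a simulated flask for an exercise; the scatter is artificial.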